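**Retrosynthetic overview**

1. 26 ⇒ 17 + 23 + 24: the C‑1′–CH2 bond is made last, by adding an isobutyl radical to the o‑quinone methide formed from terpene aldehyde 17 and diformylphloroglucinol 23; this sets C‑1′.
2. 17 ⇒ 15 ⇒ 13: equatorial methyl addition to the C‑4 ketone; rings A and B are closed together by an intramolecular Diels–Alder reaction of triene 12, which sets C‑1, C‑4a and C‑8a from C‑6.
3. 12 ⇒ 9 ⇒ 8 ⇒ 5 + 6: vinyl Grignard opening of a δ‑lactone, Baeyer–Villiger oxidation of a temporary cyclopentanone, (E)‑enoate by alkylborane addition to methyl but‑2‑ynoate.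
4. 5 ⇒ 4 ⇒ 1 + 2: rhodium‑catalysed desymmetrising hydroacylation of a Claisen‑derived dienal gives the only catalyst‑set stereocentre (C‑6).
5. 23 ⇒ 21 ⇒ 18: phloroglucinol from resorcinol by C–H borylation/oxidation, then double formylation. Ring order: temporary cyclopentanone, then rings A and B in one step; the arene comes from resorcinol.

Assumption: (S)‑BINAP is taken to give the (3R)‑ketone 5 in step 2; if the sense is the opposite, (R)‑BINAP is used and nothing else changes.

Locants in the text follow the naphthalene numbering of 26 (C‑1 side chain, C‑4 carbinol, C‑4a ring‑fusion CH, C‑6 hydroxypropyl‑bearing carbon, C‑8a angular methyl carbon); C‑1′ is the benzylic carbon. Ring A carries C‑1 to C‑4, ring B carries C‑5 to C‑8.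

**Route**

Step 1
Reactants: 1 2-methylpropanal; 2 (2E)-penta-2,4-dien-1-ol
Product: 4 3-ethenyl-2,2-dimethylpent-4-enal, via allyl vinyl ether 3 (not isolated)
Conditions: TsOH·H2O (2 mol %), hydroquinone (cat.), p-cymene, 150 °C, Dean–Stark (−H2O)
Reagents that add atoms: none
Why: Acid-catalysed condensation gives allyl vinyl ether 3, whose Claisen [3,3] rearrangement through the proximal alkene of the dienyl unit delivers the bis-vinyl methine next to the quaternary aldehyde carbon; no stereocentre is formed.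

Step 2
Reactants: 4 3-ethenyl-2,2-dimethylpent-4-enal
Product: 5 (3R)-3-ethenyl-2,2-dimethylcyclopentan-1-one
Conditions: [Rh((S)-BINAP)]ClO4 (5 mol %), CH2Cl2, 25 °C
Reagents that add atoms: none
Why: Enantioselective intramolecular alkene hydroacylation of a 4-pentenal (acyl–rhodium hydride, alkene insertion, reductive elimination), in which the chiral catalyst selects one of the two enantiotopic vinyl groups and so sets the future C‑6 centre by desymmetrisation.

Step 3
Reactants: 5 (3R)-3-ethenyl-2,2-dimethylcyclopentan-1-one; 6 methyl but-2-ynoate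
Product: 8 methyl (2E)-5-[(1S)-2,2-dimethyl-3-oxocyclopentyl]-3-methylpent-2-enoate, via alkyl-9-BBN 7 (not isolated)
Conditions: 9-BBN-H dimer, THF, 0 °C → rt; then 6, CuOAc (5 mol %), P(OPh)3 (10 mol %), t-BuOK (10 mol %), t-BuOH (1.2 equiv), 1,4-dioxane, 40 °C
Reagents that add atoms: none
Why: Anti-Markovnikov hydroboration followed by copper-catalysed conjugate addition of the alkylborane to the alkynoate (formal syn-hydroalkylation) puts the chain trans to the ester, giving the (E)-β-methyl enoate whose geometry later fixes the cis relation of the C‑1 substituent and the angular methyl.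

Step 4
Reactants: 8 methyl (2E)-5-[(1S)-2,2-dimethyl-3-oxocyclopentyl]-3-methylpent-2-enoate
Product: 9 methyl (2E)-5-[(3S)-2,2-dimethyl-6-oxooxan-3-yl]-3-methylpent-2-enoate
Conditions: m-CPBA (2 equiv), NaHCO3, CH2Cl2, rt
Reagents that add atoms: 3-chloroperoxybenzoic acid, O=C(OO)c1cccc(Cl)c1
Why: Baeyer–Villiger oxidation with migration of the quaternary carbon places the ring oxygen on the future carbinol carbon, while the electron-poor enoate is not epoxidised and the stereocentre is untouched.

Step 5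
Reactants: 9 methyl (2E)-5-[(3S)-2,2-dimethyl-6-oxooxan-3-yl]-3-methylpent-2-enoate
Product: 11 methyl (2E,6S)-6-(2-hydroxypropan-2-yl)-3-methyl-9-oxoundeca-2,10-dienoate, via magnesium lactolate 10 (not isolated)
Conditions: CH2=CHMgBr (1.1 equiv), THF, −78 °C; AcOH, −78 °C
Reagents that add atoms: vinylmagnesium bromide, C=C[Mg]Br
Why: Grignard mono-addition to the δ-lactone, which is more electrophilic than the β,β-disubstituted conjugated ester, stops at the tetrahedral lactolate 10 at −78 °C and releases the δ-hydroxy vinyl ketone on cold acidic quench.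

Step 6
Reactants: 11 methyl (2E,6S)-6-(2-hydroxypropan-2-yl)-3-methyl-9-oxoundeca-2,10-dienoate
Product: 12 methyl (2E,6S,8Z)-3-methyl-9-[(triethylsilyl)oxy]-6-{2-[(triethylsilyl)oxy]propan-2-yl}undeca-2,8,10-trienoate
Conditions: TESOTf (2.5 equiv), Et3N (4 equiv), CH2Cl2, −78 → 0 °C
Reagents that add atoms: triethylsilyl trifluoromethanesulfonate, CC[Si](CC)(CC)OS(=O)(=O)C(F)(F)F
Why: Soft enolisation of the vinyl ketone toward its α′-methylene gives the (Z)-2-silyloxy-1,3-diene and the tertiary alcohol is silylated in the same operation, the ester being too weakly acidic to react at this temperature.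

Step 7
Reactants: 12 methyl (2E,6S,8Z)-3-methyl-9-[(triethylsilyl)oxy]-6-{2-[(triethylsilyl)oxy]propan-2-yl}undeca-2,8,10-trienoate
Product: 13 methyl (1S,4aS,6S,8aS)-8a-methyl-4-[(triethylsilyl)oxy]-6-{2-[(triethylsilyl)oxy]propan-2-yl}-1,2,4a,5,6,7,8,8a-octahydronaphthalene-1-carboxylate
Conditions: PhMe (0.01 M), BHT (cat.), 170 °C, sealed tube
Reagents that add atoms: none
Why: Intramolecular Diels–Alder reaction (type 1) of the silyloxydiene with the tethered (E)-enoate, in which suprafacial addition turns the alkene geometry into the cis relation of ester and angular methyl, and the ester-endo transition state with a chair-like tether holding the bulky C‑6 substituent equatorial gives the trans ring fusion, so C‑1, C‑4a and C‑8a are set relative to C‑6.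

Step 8
Reactants: 13 methyl (1S,4aS,6S,8aS)-8a-methyl-4-[(triethylsilyl)oxy]-6-{2-[(triethylsilyl)oxy]propan-2-yl}-1,2,4a,5,6,7,8,8a-octahydronaphthalene-1-carboxylate
Product: 15 (4S,4aR,7S,8aS)-4-(hydroxymethyl)-7-(2-hydroxypropan-2-yl)-4a-methyloctahydronaphthalen-1(2H)-one, via silylated alcohol 14 (not isolated)
Conditions: LiAlH4, THF, 0 °C; then 1 M HCl, THF, rt
Reagents that add atoms: none
Why: Hydride reduction of the ester while the ketone is masked as its silyl enol ether, then acid hydrolysis of the enol ether (protonation at C‑3, so C‑4a is not touched) and of the silyl ether, the trans-decalone also being the thermodynamic epimer.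

Step 9
Reactants: 15 (4S,4aR,7S,8aS)-4-(hydroxymethyl)-7-(2-hydroxypropan-2-yl)-4a-methyloctahydronaphthalen-1(2H)-one
Product: 16 (1R,4S,4aR,7S,8aS)-4-(hydroxymethyl)-7-(2-hydroxypropan-2-yl)-1,4a-dimethyldecahydronaphthalen-1-ol
Conditions: MeLi (5 equiv), CeCl3 (5 equiv), THF, −78 → −20 °C
Reagents that add atoms: methyllithium, [Li]C
Why: Organocerium 1,2-addition without enolisation, in which the methyl group enters equatorially because axial attack is blocked by the syn-axial angular methyl, giving the axial tertiary alcohol of the target.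

Step 10
Reactants: 16 (1R,4S,4aR,7S,8aS)-4-(hydroxymethyl)-7-(2-hydroxypropan-2-yl)-1,4a-dimethyldecahydronaphthalen-1-ol
Product: 17 (1S,4R,4aS,6S,8aS)-4-hydroxy-6-(2-hydroxypropan-2-yl)-4,8a-dimethyldecahydronaphthalene-1-carbaldehyde
Conditions: TEMPO (10 mol %), PhI(OAc)2 (1.2 equiv), CH2Cl2, rt
Reagents that add atoms: none
Why: TEMPO/oxoammonium oxidation is selective for the primary alcohol, leaves both tertiary alcohols alone and is neutral enough not to epimerise C‑1.

Step 11
Reactants: 18 benzene-1,3-diol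
Product: 21 benzene-1,3,5-triol, via bis(O-boryl)resorcinol 19 (not isolated), via arylboronate 20 (not isolated)
Conditions: HBpin (4 equiv), [Ir(OMe)(cod)]2 (1.5 mol %), dtbpy (3 mol %), THF, 80 °C; then KHSO5 (as 2KHSO5·KHSO4·K2SO4), acetone–H2O, 0 °C
Reagents that add atoms: potassium peroxymonosulfate, [K+].OOS(=O)(=O)[O-]
Why: Iridium-catalysed, sterically controlled C–H borylation of resorcinol protected in the flask as its O-boryl ether takes place at C‑5, the only position not ortho to a substituent, and oxidation of the aryl–boron bond then gives the third phenol.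

Step 12
Reactants: 21 benzene-1,3,5-triol
Product: 23 2,4,6-trihydroxybenzene-1,3-dicarbaldehyde, via bis-iminium salt 22 (not isolated)
Conditions: POCl3 (2.4 equiv), DMF (2.4 equiv), EtOAc, 0 °C → rt; then H2O, 60 °C
Reagents that add atoms: N,N-dimethylformamide, CN(C)C=O; water, O
Why: Double Vilsmeier–Haack formylation of the very nucleophilic phloroglucinol, limited to two positions by stoichiometry and by deactivation of the ring after the second iminium group.

Step 13
Reactants: 17 (1S,4R,4aS,6S,8aS)-4-hydroxy-6-(2-hydroxypropan-2-yl)-4,8a-dimethyldecahydronaphthalene-1-carbaldehyde; 23 2,4,6-trihydroxybenzene-1,3-dicarbaldehyde; 24 1-iodo-2-methylpropane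
Product: 26 5-{(1R)-1-[(1R,4R,4aS,6S,8aR)-4-hydroxy-6-(2-hydroxypropan-2-yl)-4,8a-dimethyldecahydronaphthalen-1-yl]-3-methylbutyl}-2,4,6-trihydroxybenzene-1,3-dicarbaldehyde, via o-quinone methide 25 (not isolated)
Conditions: NaOAc (0.3 equiv), AcOH–PhCF3 (1:5), 80 °C; 24 (6 equiv); (TMS)3SiH (2.5 equiv) and AIBN (0.4 equiv) added over 6 h
Reagents that add atoms: none
Why: Proposed new method: Knoevenagel condensation of 17 with 23 gives o-quinone methide 25 (closest known type: three-component o-quinone methide formation from diformylphloroglucinol and an aldehyde), the nucleophilic isobutyl radical made by iodine abstraction adds to its exocyclic carbon in a Giese-type 1,4-addition driven by rearomatisation (closest known type: alkyl radical additions to quinone methides), the aryloxyl radical takes hydrogen from the silane to carry the chain, and because allylic 1,3-strain holds the C‑1 hydrogen in the plane of the methide the radical attacks the face turned away from the quaternary C‑8a, which gives the (1′R) centre.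

**Compound list**

1 | 2-methylpropanal | CC(C)C=O | starting material
2 | (2E)-penta-2,4-dien-1-ol | OC/C=C/C=C | starting material
3 | (3E)-5-[(2-methylprop-1-en-1-yl)oxy]penta-1,3-diene | CC(C)=COC/C=C/C=C | intermediate
4 | 3-ethenyl-2,2-dimethylpent-4-enal | O=CC(C)(C)C(C=C)C=C | intermediate
5 | (3R)-3-ethenyl-2,2-dimethylcyclopentan-1-one | O=C1CC[C@@H](C1(C)C)C=C | intermediate
6 | methyl but-2-ynoate | CC#CC(=O)OC | starting material
7 | (3S)-3-[2-(9-borabicyclo[3.3.1]nonan-9-yl)ethyl]-2,2-dimethylcyclopentan-1-one | O=C1CC[C@@H](C1(C)C)CCB1C2CCCC1CCC2 | intermediate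
8 | methyl (2E)-5-[(1S)-2,2-dimethyl-3-oxocyclopentyl]-3-methylpent-2-enoate | O=C1CC[C@@H](C1(C)C)CC/C(C)=C/C(=O)OC | intermediate
9 | methyl (2E)-5-[(3S)-2,2-dimethyl-6-oxooxan-3-yl]-3-methylpent-2-enoate | O=C1CC[C@@H](C(C)(C)O1)CC/C(C)=C/C(=O)OC | intermediate
10 | bromomagnesium (5S)-2-ethenyl-5-[(3E)-5-methoxy-3-methyl-5-oxopent-3-en-1-yl]-6,6-dimethyloxan-2-olate | C=CC1(O[Mg]Br)CC[C@@H](C(C)(C)O1)CC/C(C)=C/C(=O)OC | intermediate
11 | methyl (2E,6S)-6-(2-hydroxypropan-2-yl)-3-methyl-9-oxoundeca-2,10-dienoate | C=CC(=O)CC[C@@H](C(C)(C)O)CC/C(C)=C/C(=O)OC | intermediate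
12 | methyl (2E,6S,8Z)-3-methyl-9-[(triethylsilyl)oxy]-6-{2-[(triethylsilyl)oxy]propan-2-yl}undeca-2,8,10-trienoate | C=C/C(O[Si](CC)(CC)CC)=C/C[C@@H](C(C)(C)O[Si](CC)(CC)CC)CC/C(C)=C/C(=O)OC | intermediate
13 | methyl (1S,4aS,6S,8aS)-8a-methyl-4-[(triethylsilyl)oxy]-6-{2-[(triethylsilyl)oxy]propan-2-yl}-1,2,4a,5,6,7,8,8a-octahydronaphthalene-1-carboxylate | COC(=O)[C@H]1CC=C(O[Si](CC)(CC)CC)[C@H]2C[C@@H](C(C)(C)O[Si](CC)(CC)CC)CC[C@]12C | intermediate
14 | [(1S,4aS,6S,8aR)-8a-methyl-4-[(triethylsilyl)oxy]-6-{2-[(triethylsilyl)oxy]propan-2-yl}-1,2,4a,5,6,7,8,8a-octahydronaphthalen-1-yl]methanol | OC[C@H]1CC=C(O[Si](CC)(CC)CC)[C@H]2C[C@@H](C(C)(C)O[Si](CC)(CC)CC)CC[C@]12C | intermediate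
15 | (4S,4aR,7S,8aS)-4-(hydroxymethyl)-7-(2-hydroxypropan-2-yl)-4a-methyloctahydronaphthalen-1(2H)-one | OC[C@H]1CCC(=O)[C@H]2C[C@@H](C(C)(C)O)CC[C@]12C | intermediate
16 | (1R,4S,4aR,7S,8aS)-4-(hydroxymethyl)-7-(2-hydroxypropan-2-yl)-1,4a-dimethyldecahydronaphthalen-1-ol | OC[C@H]1CC[C@@](C)(O)[C@H]2C[C@@H](C(C)(C)O)CC[C@]12C | intermediate
17 | (1S,4R,4aS,6S,8aS)-4-hydroxy-6-(2-hydroxypropan-2-yl)-4,8a-dimethyldecahydronaphthalene-1-carbaldehyde | O=C[C@H]1CC[C@@](C)(O)[C@H]2C[C@@H](C(C)(C)O)CC[C@]12C | intermediate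
18 | benzene-1,3-diol | Oc1cccc(O)c1 | starting material
19 | 1,3-bis[(4,4,5,5-tetramethyl-1,3,2-dioxaborolan-2-yl)oxy]benzene | CC1(C)OB(Oc2cccc(OB3OC(C)(C)C(C)(C)O3)c2)OC1(C)C | intermediate
20 | 2,2'-{[5-(4,4,5,5-tetramethyl-1,3,2-dioxaborolan-2-yl)-1,3-phenylene]bis(oxy)}bis(4,4,5,5-tetramethyl-1,3,2-dioxaborolane) | CC1(C)OB(Oc2cc(OB3OC(C)(C)C(C)(C)O3)cc(B3OC(C)(C)C(C)(C)O3)c2)OC1(C)C | intermediate
21 | benzene-1,3,5-triol | Oc1cc(O)cc(O)c1 | intermediate
22 | N,N'-[(2,4,6-trihydroxy-1,3-phenylene)dimethylidyne]bis(N-methylmethanaminium) dichloride | C[N+](C)=Cc1c(O)cc(O)c(C=[N+](C)C)c1O.[Cl-].[Cl-] | intermediate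
23 | 2,4,6-trihydroxybenzene-1,3-dicarbaldehyde | O=Cc1c(O)cc(O)c(C=O)c1O | intermediate
24 | 1-iodo-2-methylpropane | CC(C)CI | starting material
25 | 5-{[(1R,4R,4aS,6S,8aR)-4-hydroxy-6-(2-hydroxypropan-2-yl)-4,8a-dimethyldecahydronaphthalen-1-yl]methylidene}-2,4-dihydroxy-6-oxocyclohexa-1,3-diene-1,3-dicarbaldehyde | O=CC1=C(O)C(C=O)=C(O)C(=C[C@H]2CC[C@@](C)(O)[C@H]3C[C@@H](C(C)(C)O)CC[C@]23C)C1=O | intermediate
26 | 5-{(1R)-1-[(1R,4R,4aS,6S,8aR)-4-hydroxy-6-(2-hydroxypropan-2-yl)-4,8a-dimethyldecahydronaphthalen-1-yl]-3-methylbutyl}-2,4,6-trihydroxybenzene-1,3-dicarbaldehyde | CC(C)C[C@@H](c1c(O)c(C=O)c(O)c(C=O)c1O)[C@H]1CC[C@@](C)(O)[C@H]2C[C@@H](C(C)(C)O)CC[C@]12C | target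

**Step count and risks**

Total step count: 13. Longest linear sequence: 11 (steps 1 to 10, then step 13); steps 11 and 12 form the short aryl branch.

The three steps most likely to fail:

Step 13. The hindered aldehyde 17 may form methide 25 slowly, the isobutyl radical may be reduced by the silane before it finds the transient methide, and the C‑1′ selectivity rests on a conformational argument only; the minor C‑1′ epimer would have to be removed by chromatography. The fallback sets out from 17 and 23 and comes back at 26. The same condensation is run in the presence of (2-methylprop-1-en-1-yl)boronic acid and a chiral 3,3′-dibromo-BINOL catalyst. The boronate, bound to the phenol oxygen, then transfers its alkenyl group to the methide in a polar 1,4-addition whose face is set by the catalyst, and this gives the 3-methylbut-2-enyl adduct 5-{(1R)-1-[(1R,4R,4aS,6S,8aR)-4-hydroxy-6-(2-hydroxypropan-2-yl)-4,8a-dimethyldecahydronaphthalen-1-yl]-3-methylbut-2-en-1-yl}-2,4,6-trihydroxybenzene-1,3-dicarbaldehyde F1. Hydrogenation of the trisubstituted alkene of F1 with [Ir(cod)(PCy3)(py)]PF6 under H2 in CH2Cl2 then gives 26.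

Step 7. The β,β-disubstituted enoate is a sluggish dienophile and the cis-fused transition state may compete; its product is a separable diastereomer that cannot be converted into 13, so this costs yield, not enantiopurity. The fallback sets out from 11 and comes back at 13. Silylation of the tertiary alcohol alone (TESOTf, 2,6-lutidine, −78 °C) gives the enone silyl ether methyl (2E,6S)-3-methyl-9-oxo-6-{2-[(triethylsilyl)oxy]propan-2-yl}undeca-2,10-dienoate F2. LiHMDS at −78 °C then forms the cross-conjugated lithium dienolate, which closes ring B by Michael addition to the enoate and ring A by Michael addition of the new ester enolate to the vinyl ketone (anionic double Michael reaction). The final ketone enolate is trapped with TESCl as 13.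

Step 5. Over-addition of the Grignard reagent to the released vinyl ketone, or attack at the enoate, would erode the yield. The fallback sets out from 9 and comes back at 11. Me(MeO)NH·HCl and i-PrMgCl open the lactone to the hydroxy Weinreb amide methyl (2E,6S)-6-(2-hydroxypropan-2-yl)-9-[methoxy(methyl)amino]-3-methyl-9-oxonon-2-enoate F3. Treatment of F3 with CH2=CHMgBr (2.2 equiv) gives a stable chelate that cannot add a second equivalent and releases 11 on cold acidic quench.

Further compounds
F1 | step 13 | 5-{(1R)-1-[(1R,4R,4aS,6S,8aR)-4-hydroxy-6-(2-hydroxypropan-2-yl)-4,8a-dimethyldecahydronaphthalen-1-yl]-3-methylbut-2-en-1-yl}-2,4,6-trihydroxybenzene-1,3-dicarbaldehyde | CC(C)=C[C@@H](c1c(O)c(C=O)c(O)c(C=O)c1O)[C@H]1CC[C@@](C)(O)[C@H]2C[C@@H](C(C)(C)O)CC[C@]12C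
F2 | step 7 | methyl (2E,6S)-3-methyl-9-oxo-6-{2-[(triethylsilyl)oxy]propan-2-yl}undeca-2,10-dienoate | C=CC(=O)CC[C@@H](C(C)(C)O[Si](CC)(CC)CC)CC/C(C)=C/C(=O)OC
F3 | step 5 | methyl (2E,6S)-6-(2-hydroxypropan-2-yl)-9-[methoxy(methyl)amino]-3-methyl-9-oxonon-2-enoate | CON(C)C(=O)CC[C@@H](C(C)(C)O)CC/C(C)=C/C(=O)OC
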